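**Assumption:** the target has no stereocentre and no stereogenic double bond (the maleimide alkene is fixed in its ring), so there is no enantiomer to control; the route delivers the single compound the SMILES describes.

## Retrosynthetic overview

- The maleimide is opened at its two imide C–N bonds by formally deleting the nitrogen atom, which leads back to a 3,4-diarylcyclobutene-1,2-dione. In the forward direction this is a nitrogen-atom insertion (aza-Baeyer–Villiger ring expansion, four- to five-membered ring).
- The diaryl cyclobutenedione is cut at the imidazol-5-yl–C(sp2) bond (Stille) to an indolyl chlorocyclobutenedione and a 5-stannylimidazole.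
- The indolyl chlorocyclobutenedione is cut at the indole C3–C bond (Friedel–Crafts) to 6-bromoindole and squaric acid dichloride.
- Ring order: indole, imidazole and the four-membered ring are bought. The maleimide is the only ring formed, and it is formed last.

## Route

Step 1
Reactants: 1 6-bromo-1H-indole; 2 3,4-dichlorocyclobut-3-ene-1,2-dione (squaric acid dichloride, 1.1 equiv)
Product: 3 3-(6-bromo-1H-indol-3-yl)-4-chlorocyclobut-3-ene-1,2-dione
Conditions: Et2O, 0 °C to rt, product filtered off
Reagents that add atoms: none
Why: Uncatalysed Friedel–Crafts-type vinylogous acylation (addition–elimination at a chlorovinyl carbon) at the nucleophilic indole C3, a reaction established for indole itself; the product is a deactivated vinylogous amide chloride, so the second chloride is kept and no stereocentre is formed.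

Step 2
Reactants: 3 3-(6-bromo-1H-indol-3-yl)-4-chlorocyclobut-3-ene-1,2-dione; 4 1-methyl-5-(tributylstannyl)-1H-imidazole (1.1 equiv)
Product: 5 3-(6-bromo-1H-indol-3-yl)-4-(1-methyl-1H-imidazol-5-yl)cyclobut-3-ene-1,2-dione
Conditions: Pd2(dba)3 (2.5 mol %), P(2-furyl)3 (10 mol %), CuI (10 mol %), MeCN, 50 °C
Reagents that add atoms: none
Why: Stille cross-coupling of a halocyclobutenedione; zerovalent palladium inserts into the acid-chloride-like C–Cl bond far faster than into the aryl C–Br bond at 50 °C, and CuI speeds transmetalation of the imidazol-5-ylstannane.

Step 3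
Reactants: 5 3-(6-bromo-1H-indol-3-yl)-4-(1-methyl-1H-imidazol-5-yl)cyclobut-3-ene-1,2-dione
Product: 7 didemnimide D, via aza-Criegee adduct 6 (not isolated)
Conditions: Ph2P(O)ONH2 (1.5 equiv), HFIP (1,1,1,3,3,3-hexafluoropropan-2-ol), 25 °C
Reagents that add atoms: O-(diphenylphosphinyl)hydroxylamine, NOP(=O)(c1ccccc1)c1ccccc1
Why: Proposed new method: nitrogen-atom insertion into the C(O)–C(O) bond of a cyclobutene-1,2-dione (aza-Baeyer–Villiger ring expansion), in which the alpha-effect amine of Ph2P(O)ONH2 adds to the more electrophilic strained carbonyl (the one next to the indolyl-bearing carbon, the other being a vinylogous amide) to give carbinolamine 6, whose acyl carbon then shifts from carbon to nitrogen with loss of diphenylphosphinate, driven by four-ring strain release and the weak N–O bond, so that both imide C–N bonds and the maleimide ring form in one operation; attack at either carbonyl gives the same imide, a Beckmann-type fragmentation to a cyano acylium ion would reclose to the same ring, and HFIP activates the carbonyl while hydrogen-bonding the imidazole nitrogen against N-amination; the closest known reaction types are the aza-Baeyer–Villiger ring expansion of cyclobutanones to gamma-lactams with amino diphenylphosphinates and the peroxide Baeyer–Villiger oxidation of diarylcyclobutenediones to maleic anhydrides.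

## Compound list

1 | 6-bromo-1H-indole | Brc1ccc2cc[nH]c2c1 | starting material
2 | 3,4-dichlorocyclobut-3-ene-1,2-dione (squaric acid dichloride) | O=C1C(=O)C(Cl)=C1Cl | starting material
3 | 3-(6-bromo-1H-indol-3-yl)-4-chlorocyclobut-3-ene-1,2-dione | O=C1C(=O)C(c2c[nH]c3cc(Br)ccc23)=C1Cl | intermediate
4 | 1-methyl-5-(tributylstannyl)-1H-imidazole | CCCC[Sn](CCCC)(CCCC)c1cncn1C | starting material
5 | 3-(6-bromo-1H-indol-3-yl)-4-(1-methyl-1H-imidazol-5-yl)cyclobut-3-ene-1,2-dione | Cn1cncc1C1=C(c2c[nH]c3cc(Br)ccc23)C(=O)C1=O | intermediate
6 | aza-Criegee adduct, 3-(6-bromo-1H-indol-3-yl)-4-{[(diphenylphosphoryl)oxy]amino}-4-hydroxy-2-(1-methyl-1H-imidazol-5-yl)cyclobut-2-en-1-one (racemic, not isolated) | Cn1cncc1C1=C(c2c[nH]c3cc(Br)ccc23)C(O)(NOP(=O)(c2ccccc2)c2ccccc2)C1=O | intermediate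
7 | didemnimide D, 3-(6-bromo-1H-indol-3-yl)-4-(1-methyl-1H-imidazol-5-yl)-1H-pyrrole-2,5-dione | Cn1cncc1C1=C(c2c[nH]c3cc(Br)ccc23)C(=O)NC1=O | target

## Step count and risks

Total step count: 3. Longest linear sequence: 3 steps (1 to 3 to 5 to 7).

The three steps most likely to fail, most risky first:

**Step 3 (proposed new nitrogen insertion).** Possible failures are migration of the vinyl carbon instead of the acyl carbon (giving the isomeric 1H-pyrrole-2,3-dione), N-amination of the imidazole, or ring opening of the carbinolamine. The fallback uses known chemistry, sets out from 5 and comes back at 7. Oxygen is inserted in place of nitrogen: 5 is treated with 30% H2O2 in AcOH at 25 °C, the established Baeyer–Villiger ring expansion of diarylcyclobutenediones, to give 3-(6-bromo-1H-indol-3-yl)-4-(1-methyl-1H-imidazol-5-yl)furan-2,5-dione F3. The anhydride is then converted to the NH imide with HN(SiMe3)2 and MeOH in DMF at 25 °C (ammonia released in the flask, ring opening to the amic acid, silyl-assisted ring closure), which gives 7.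

**Step 2 (Stille coupling).** Possible failures are quaternisation of the basic imidazole nitrogen of 4 by the vinylogous acid chloride 3, protodestannylation by the acidic indole N–H, or competing insertion at C–Br. The fallback sets out from 3 and comes back at 5. The chloride is first exchanged for a thioether with 4-methylbenzenethiol and Et3N in CH2Cl2 at 0 °C, giving 3-(6-bromo-1H-indol-3-yl)-4-[(4-methylphenyl)sulfanyl]cyclobut-3-ene-1,2-dione F2, which is inert to nitrogen nucleophiles. F2 is then joined to 4 in a neutral Liebeskind–Srogl-type thioorganic coupling, which activates the C–S bond with a stoichiometric copper carboxylate instead of relying on the C–Cl bond: Pd(PPh3)4 (5 mol %, zerovalent palladium), Cu(O2CC4H3S) (copper thiophene-2-carboxylate, monovalent copper, 1.5 equiv), THF, 50 °C, to give 5.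

**Step 1 (uncatalysed Friedel–Crafts reaction).** Possible failures are sluggish reaction of the bromine-deactivated indole or acid-promoted oligomerisation by the HCl formed. The fallback sets out from 1 and comes back at 3. The neutral arene is replaced by a metalated indole: 1 is deprotonated with EtMgBr in toluene/THF at 0 °C to give (6-bromo-1H-indol-1-yl)magnesium bromide F1. F1 (2 equiv, one acting as base and recovered as 1) is added to 2 at −40 °C to rt; it attacks through C3 in an addition–elimination, as indolyl Grignard reagents do with dihalomaleimides, and gives 3 after aqueous NH4Cl work-up.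

## Further compounds

F1 | step 1 | (6-bromo-1H-indol-1-yl)magnesium bromide | Br[Mg]n1ccc2ccc(Br)cc21
F2 | step 2 | 3-(6-bromo-1H-indol-3-yl)-4-[(4-methylphenyl)sulfanyl]cyclobut-3-ene-1,2-dione | Cc1ccc(SC2=C(c3c[nH]c4cc(Br)ccc34)C(=O)C2=O)cc1
F3 | step 3 | 3-(6-bromo-1H-indol-3-yl)-4-(1-methyl-1H-imidazol-5-yl)furan-2,5-dione | Cn1cncc1C1=C(c2c[nH]c3cc(Br)ccc23)C(=O)OC1=O
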